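1. Late in Friday's run the target barely moves, 19.5% at 8.00 min and 19.8% at 10.0 min, while 79.8% of the starting material still stands. So I reckon each flask by its plateau and by how soon it gets there.

| setting | Wednesday's | Friday's | Thursday's | larch | ash |
|---|---|---|---|---|---|
| starting material | 0.050 M | 0.050 M | 0.050 M | 0.050 M | 0.050 M |
| second substrate | 0.035 M | 0.055 M | 0.025 M | 0.0250 M | 0.0250 M |
| partner | 0.060 M | 0.060 M | 0.060 M | 0.0600 M | 0.0600 M |
| free catalyst | 0.50 mM | 0.50 mM | 0.25 mM | 0.50 mM | 0.50 mM |
| temperature | 20 °C | 38 °C | 20 °C | 50 °C | 25 °C |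
| remark | run made earlier | run made earlier | run made earlier |  |  |
| time |  |  |  | 5.0 min | 5.0 min |

| run | time / min | target / % | starting material / % |
|---|---|---|---|
| Wednesday's | 4.00 | 9.0 | 90.1 |
| Wednesday's | 6.00 | 11.7 | 87.8 |
| Wednesday's | 12.0 | 15.3 | 83.8 |
| Wednesday's | 20.0 | 17.1 | 82.5 |
| Friday's | 0.667 | 6.7 | 93.0 |
| Friday's | 2.00 | 12.9 | 86.3 |
| Friday's | 4.00 | 16.8 | 82.5 |
| Friday's | 5.00 | 18.0 | 81.1 |
| Friday's | 8.00 | 19.5 | 80.0 |
| Friday's | 10.0 | 19.8 | 79.8 |
| Thursday's | 4.00 | 4.9 | 94.7 |
| Thursday's | 8.00 | 7.3 | 92.4 |
| Thursday's | 12.0 | 8.8 | 91.4 |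
| Thursday's | 20.0 | 10.3 | 89.1 |

(readings scatter by 0.3 percentage points)

* the flask that comes out highest in amount of target, in percent of the starting material charged, or "all alike" when all lie within 1.5 percentage points (larch / ash / all alike)
* target at the end, in percent of the starting material charged, larch
* target at the end, in percent of the starting material charged, ash



2. Thursday's run has the second substrate of both new flasks, and its last reading gives 20.6. I call this the turnover allowance, the target made by the plateau per catalyst charged. That run is still rising, so the figure errs low. On the charges of larch and ash it means a plateau of 20.6%, provided the allowance holds at their temperatures.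

3. I replace each curve by one exponential and call its stall time the time in which the gap to the plateau shrinks by a factor e. Wednesday's first and last readings give 5.35 min. That curve then gives 15.3% at 12.0 min, and the unused reading there is 15.3%.

4. Friday's run, warmer and with more second substrate, gives 1.61 min, and I put the whole change down to temperature, which is an assumption. Taking the logarithm of the stall time as straight in temperature, I get the ladder from the fastest: larch 0.726 min, Friday's run 1.61 min, ash 3.84 min, Wednesday's run 5.35 min.

5. Larch's stall time is far shorter than the 5.0 min of the run, so I reckon larch on its plateau. Ash's is closer to it, and by this reckoning ash fills 72.8% of the plateau. I commit to 20.6% for larch, though its 50 °C lies beyond the warmest run, and to that share of the plateau for ash, which puts larch above ash.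

6. The forecast says larch, with 27% for larch, above mine, and 14% for ash, which is 68.0% of my plateau against my share of 72.8%. Its ground is: “The target stops rising while starting material remains”.

    starting material + free catalyst ⇌ catalyst intermediate A (K = 2800 M⁻¹, k = 6.70 M⁻¹ s⁻¹, Ea = 57.0 kJ mol⁻¹, ΔH = 3.00 kJ mol⁻¹)
    partner + catalyst intermediate A ⇌ free catalyst + target (K = 4.10, k = 5.00 M⁻¹ s⁻¹, Ea = 52.0 kJ mol⁻¹, ΔH = −14.0 kJ mol⁻¹)
    second substrate + free catalyst ⇌ catalyst intermediate B (K = 43.0 M⁻¹, k = 16.0 M⁻¹ s⁻¹, Ea = 37.0 kJ mol⁻¹, ΔH = −19.0 kJ mol⁻¹)
    partner + catalyst intermediate B → free catalyst + second product (k = 4.10 M⁻¹ s⁻¹, Ea = 53.0 kJ mol⁻¹)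
    2 partner → self-condensation product (k = 0.210 M⁻¹ s⁻¹, Ea = 48.0 kJ mol⁻¹)
    (constants at 25 °C)

Larch gives 23.2% and ash 13.6%, so larch stands highest, as the forecast said. Larch's target is 23.2 turnovers of catalyst against the allowance of 20.6. By its forward rate, the step of partner with catalyst intermediate A would halve larch's partner in 1.5 min at 0.101 min, yet partner is down to 2.06% of its charge at 2.50 min. At the end of larch, self-condensation product holds 78.5% of the partner charged and target 19.3%. For larch's neighbour with 0.20 M of starting material, the allowance reckons 5.15%, and that flask gives 7.04%.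

The earlier runs and the new flask are simulated from invented constants; the scatter is artificial.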